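**Retrosynthetic overview**

1. The furan ring is opened last (O1–C2 and C2–aryl bonds of the benzofuran): an ortho-ethynylphenol (phloroglucinol half, already carrying the 1,1-dimethylallyl group) is joined to a 5-bromo-2,2-dimethylchroman (resorcinol half) by coupling–cyclization; three MOM ethers are removed at the end.
2. The pyran ring of the chroman is closed at C3–C4 by titanium-mediated reductive coupling (McMurry) of an aryl aldehyde (C4) with an α-aryloxyisobutyraldehyde (C3), two carbonyl carbons of like polarity. The C3=C4 alkene is hydrogenated before the vinyl group enters the molecule.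
3. Enabling feature: in the pyran ring C2 is quaternary (O1 and two methyls), and C4 sits on C4a of the resorcinol ring, ortho to O1 (C8a) and para to the C7 oxygen. C3 can therefore be a non-enolizable aldehyde that arrives with C2 in one O-alkylation, and C4 is the formyl group that resorcinol formylation puts exactly there.
4. The 1,1-dimethylallyl group comes from an aromatic Claisen rearrangement of the 4-O-prenyl ether of 2,4,6-trihydroxybenzaldehyde (ortho positions equivalent, para position blocked by the formyl group).
5. Order of ring formation: pyran ring (step 4), then furan ring (step 10).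

Key step: step 4

Remark: the target has no stereocentre; 2-bromo-2-methylpropanal is taken as a purchasable reagent.

**Step 1**
Reactants: 1 5-bromobenzene-1,3-diol
Product: 3 2-bromo-4,6-dihydroxybenzaldehyde, via aryl iminium chloride 2 (not isolated)
Conditions: POCl3, DMF, MeCN, −15 °C → rt; then H2O, 50 °C
Reagents that add atoms: N,N-dimethylformamide, CN(C)C=O; water, O
Why: Vilsmeier–Haack formylation of a 5-substituted resorcinol should go para to one hydroxyl and ortho to the other (next to bromine), the position between the two hydroxyls being the more hindered one.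

**Step 2**
Reactants: 3 2-bromo-4,6-dihydroxybenzaldehyde
Product: 4 2-bromo-6-hydroxy-4-(methoxymethoxy)benzaldehyde
Conditions: MOMCl (1.05 equiv), i-Pr2NEt, CH2Cl2, 0 °C
Reagents that add atoms: chloromethyl methyl ether, COCCl
Why: O-alkylation (acetal protection) should take the more acidic hydroxyl para to the formyl group and leave the ortho hydroxyl, which is hydrogen-bonded to the carbonyl, free.

**Step 3**
Reactants: 4 2-bromo-6-hydroxy-4-(methoxymethoxy)benzaldehyde; 5 2-bromo-2-methylpropanal
Product: 6 2-bromo-4-(methoxymethoxy)-6-[(2-methyl-1-oxopropan-2-yl)oxy]benzaldehyde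
Conditions: K2CO3, DMF, rt → 45 °C
Reagents that add atoms: none
Why: Williamson-type substitution of the phenoxide at a tertiary α-bromo carbonyl carbon, as in aryloxyisobutyrate (fibrate) syntheses; the new α-carbon has no hydrogen, so neither aldol chemistry nor Rap–Stoermer-type closure onto the ortho formyl group can follow.

**Step 4**
Reactants: 6 2-bromo-4-(methoxymethoxy)-6-[(2-methyl-1-oxopropan-2-yl)oxy]benzaldehyde
Product: 8 5-bromo-7-(methoxymethoxy)-2,2-dimethyl-2H-chromene, via titanium diolate 7 (not isolated)
Conditions: TiCl3(DME)1.5, Zn(Cu), DME, reflux; 6 added by syringe pump over 20 h (high dilution)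
Reagents that add atoms: none
Why: Intramolecular McMurry reaction: single-electron transfer from low-valent titanium turns the carbonyl groups into titanium-bound ketyl species, C4 and C3 (both electrophilic carbonyl carbons in 6, hence of like polarity) join to the cyclic titanium diolate 7, and at reflux the oxophilic titanium surface removes both oxygens to leave the C3=C4 double bond of 8. The closest known reaction type is the titanium-mediated reductive cyclization of tethered aryl carbonyl/alkyl carbonyl pairs to cycloalkenes and 2H-chromenes. The pyran ring is closed by a six-membered-ring pinacol-type coupling in which both reacting carbons end up inside the ring, and the ring allows only the cis alkene. No stereocentre has to be controlled, because the two carbinol centres of 7 form without control and both become sp2 carbons in 8. The step needs ring closure instead of chain growth and must spare the C2–O1 bond, the aryl bromide and the acetal: slow addition at high dilution, the six-membered ring size, the gem-dimethyl group at C2 (Thorpe–Ingold effect, no α-hydrogen at either aldehyde) and the fixed ortho relationship of C4 and O1 on the benzene ring secure the first, and the easier reduction of the aromatic aldehyde, whose ketyl then takes the neighbouring aliphatic carbonyl as acceptor, should keep a free C3 ketyl (the species that could expel the aryloxy group) from building up.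

**Step 5**
Reactants: 8 5-bromo-7-(methoxymethoxy)-2,2-dimethyl-2H-chromene
Product: 9 5-bromo-7-(methoxymethoxy)-2,2-dimethyl-3,4-dihydro-2H-chromene
Conditions: H2 (3 atm), RhCl(PPh3)3 (5 mol %), benzene–EtOH 1:1, rt
Reagents that add atoms: none
Why: Homogeneous catalytic hydrogenation with RhCl(PPh3)3 should saturate the cis-disubstituted styrene-type C3=C4 bond without hydrogenolysis of the aryl bromide or the acetal, which palladium on carbon would risk.

**Step 6**
Reactants: 10 2,4,6-trihydroxybenzaldehyde; 11 3-methylbut-2-en-1-ol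
Product: 12 2,6-dihydroxy-4-[(3-methylbut-2-en-1-yl)oxy]benzaldehyde
Conditions: PPh3, DIAD, THF, 0 °C → rt
Reagents that add atoms: none
Why: Mitsunobu etherification should select the 4-hydroxyl, the most acidic one and the only one not hydrogen-bonded to the formyl group, and avoids the C-alkylation that prenyl halides and base cause with phloroglucinols.

**Step 7**
Reactants: 12 2,6-dihydroxy-4-[(3-methylbut-2-en-1-yl)oxy]benzaldehyde
Product: 14 2,4,6-trihydroxy-3-(2-methylbut-3-en-2-yl)benzaldehyde, via ortho-dienone 13 (not isolated)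
Conditions: N,N-diethylaniline, 185 °C, sealed tube
Reagents that add atoms: none
Why: Aromatic Claisen rearrangement ([3,3]-sigmatropic shift, then tautomerization) turns the prenyl ether into the ortho 1,1-dimethylallyl group; the two ortho positions are equivalent by symmetry and the para position carries the formyl group, so neither a regioisomer nor a further shift to the para position is possible.

**Step 8**
Reactants: 14 2,4,6-trihydroxy-3-(2-methylbut-3-en-2-yl)benzaldehyde
Product: 15 2-hydroxy-4,6-bis(methoxymethoxy)-3-(2-methylbut-3-en-2-yl)benzaldehyde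
Conditions: MOMCl (2.1 equiv), i-Pr2NEt, CH2Cl2, 0 °C → rt
Reagents that add atoms: chloromethyl methyl ether, COCCl
Why: O-alkylation (acetal protection) should take the 4- and 6-hydroxyls, while the 2-hydroxyl, wedged between the formyl group (hydrogen bond) and the quaternary carbon of the 1,1-dimethylallyl group, stays free.

**Step 9**
Reactants: 15 2-hydroxy-4,6-bis(methoxymethoxy)-3-(2-methylbut-3-en-2-yl)benzaldehyde
Product: 16 2-ethynyl-3,5-bis(methoxymethoxy)-6-(2-methylbut-3-en-2-yl)phenol
Conditions: dimethyl (1-diazo-2-oxopropyl)phosphonate, K2CO3, MeOH, rt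
Reagents that add atoms: dimethyl (1-diazo-2-oxopropyl)phosphonate, CC(=O)C(=[N+]=[N-])P(=O)(OC)OC
Why: Seyferth–Gilbert homologation in its Ohira–Bestmann form converts the aldehyde into the terminal alkyne under mild base that should leave the phenol, the acetals and the vinyl group untouched.

**Step 10**
Reactants: 9 5-bromo-7-(methoxymethoxy)-2,2-dimethyl-3,4-dihydro-2H-chromene; 16 2-ethynyl-3,5-bis(methoxymethoxy)-6-(2-methylbut-3-en-2-yl)phenol
Product: 18 4,6-bis(methoxymethoxy)-2-[7-(methoxymethoxy)-2,2-dimethyl-3,4-dihydro-2H-chromen-5-yl]-7-(2-methylbut-3-en-2-yl)-1-benzofuran, via diarylalkyne 17 (not isolated)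
Conditions: PdCl2(PPh3)2 (5 mol %), CuI (5 mol %), Et3N, DMF, 80 °C
Reagents that add atoms: none
Why: Sonogashira coupling of the aryl bromide with the ortho-ethynylphenol, followed in the same pot by 5-endo-dig addition of the phenol oxygen to the metal-activated alkyne (the coupling–cyclization route to 2-arylbenzofurans), should close the furan ring with the 1,1-dimethylallyl group next to the ring oxygen.

**Step 11**
Reactants: 18 4,6-bis(methoxymethoxy)-2-[7-(methoxymethoxy)-2,2-dimethyl-3,4-dihydro-2H-chromen-5-yl]-7-(2-methylbut-3-en-2-yl)-1-benzofuran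
Product: 19 2-(7-hydroxy-2,2-dimethyl-3,4-dihydro-2H-chromen-5-yl)-7-(2-methylbut-3-en-2-yl)-1-benzofuran-4,6-diol
Conditions: 3 M HCl (aq), MeOH, 45 °C
Reagents that add atoms: none
Why: Acid-catalysed acetal cleavage (transacetalization to dimethoxymethane) should free the three phenols under conditions mild enough for the benzofuran, the chroman and the 1,1-dimethylallyl group.

**Compound list**

1 | 5-bromobenzene-1,3-diol | Oc1cc(O)cc(Br)c1 | starting material
2 | [(2-bromo-4,6-dihydroxyphenyl)methylidene]dimethylammonium chloride | C[N+](C)=Cc1c(O)cc(O)cc1Br.[Cl-] | intermediate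
3 | 2-bromo-4,6-dihydroxybenzaldehyde | O=Cc1c(O)cc(O)cc1Br | intermediate
4 | 2-bromo-6-hydroxy-4-(methoxymethoxy)benzaldehyde | O=Cc1c(O)cc(OCOC)cc1Br | intermediate
5 | 2-bromo-2-methylpropanal | CC(C)(Br)C=O | starting material
6 | 2-bromo-4-(methoxymethoxy)-6-[(2-methyl-1-oxopropan-2-yl)oxy]benzaldehyde | O=Cc1c(OC(C)(C)C=O)cc(OCOC)cc1Br | intermediate
7 | titanium 3,4-diolate of 5-bromo-7-(methoxymethoxy)-2,2-dimethyl-3,4-dihydro-2H-chromene, drawn as the monomeric dichlorotitanium chelate (tetravalent titanium; ring fusion necessarily cis, racemic) | CC1(C)Oc2cc(OCOC)cc(Br)c2C2O[Ti](Cl)(Cl)OC12 | intermediate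
8 | 5-bromo-7-(methoxymethoxy)-2,2-dimethyl-2H-chromene | CC1(C)C=Cc2c(Br)cc(OCOC)cc2O1 | intermediate
9 | 5-bromo-7-(methoxymethoxy)-2,2-dimethyl-3,4-dihydro-2H-chromene | CC1(C)CCc2c(Br)cc(OCOC)cc2O1 | intermediate
10 | 2,4,6-trihydroxybenzaldehyde | O=Cc1c(O)cc(O)cc1O | starting material
11 | 3-methylbut-2-en-1-ol | CC(C)=CCO | starting material
12 | 2,6-dihydroxy-4-[(3-methylbut-2-en-1-yl)oxy]benzaldehyde | O=Cc1c(O)cc(OCC=C(C)C)cc1O | intermediate
13 | 2,6-dihydroxy-3-(2-methylbut-3-en-2-yl)-4-oxocyclohexa-1,5-diene-1-carbaldehyde (racemic at C3) | O=CC1=C(O)C(C(C)(C)C=C)C(=O)C=C1O | intermediate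
14 | 2,4,6-trihydroxy-3-(2-methylbut-3-en-2-yl)benzaldehyde | O=Cc1c(O)cc(O)c(C(C)(C)C=C)c1O | intermediate
15 | 2-hydroxy-4,6-bis(methoxymethoxy)-3-(2-methylbut-3-en-2-yl)benzaldehyde | O=Cc1c(OCOC)cc(OCOC)c(C(C)(C)C=C)c1O | intermediate
16 | 2-ethynyl-3,5-bis(methoxymethoxy)-6-(2-methylbut-3-en-2-yl)phenol | C#Cc1c(OCOC)cc(OCOC)c(C(C)(C)C=C)c1O | intermediate
17 | 2-{[7-(methoxymethoxy)-2,2-dimethyl-3,4-dihydro-2H-chromen-5-yl]ethynyl}-3,5-bis(methoxymethoxy)-6-(2-methylbut-3-en-2-yl)phenol | C=CC(C)(C)c1c(O)c(C#Cc2cc(OCOC)cc3OC(C)(C)CCc23)c(OCOC)cc1OCOC | intermediate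
18 | 4,6-bis(methoxymethoxy)-2-[7-(methoxymethoxy)-2,2-dimethyl-3,4-dihydro-2H-chromen-5-yl]-7-(2-methylbut-3-en-2-yl)-1-benzofuran | C=CC(C)(C)c1c(OCOC)cc(OCOC)c2cc(-c3cc(OCOC)cc4c3CCC(C)(C)O4)oc12 | intermediate
19 | 2-(7-hydroxy-2,2-dimethyl-3,4-dihydro-2H-chromen-5-yl)-7-(2-methylbut-3-en-2-yl)-1-benzofuran-4,6-diol (CNP0300714.0) | C=CC(C)(C)c1c(O)cc(O)c2cc(-c3cc(O)cc4c3CCC(C)(C)O4)oc12 | target

**Step count and risks**

Total steps: 11. Longest linear sequence: 7 steps (steps 1–5, 10 and 11).

The three steps most likely to fail: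

1. Step 4 (key step). The aryloxy group may be expelled from C2 once a ketyl forms at C3 (reductive C–O cleavage). The coupling may also stop at the diolate stage or run between molecules, and the carbon–bromine bond may be reduced. The fallback closes the same C3–C4 bond by olefin metathesis; it sets out from 4 and also bypasses step 3. CuCl2-catalysed O-alkylation of 4 with 3-chloro-3-methylbut-1-yne (DBU, MeCN, 0 °C) should give 2-bromo-4-(methoxymethoxy)-6-[(2-methylbut-3-yn-2-yl)oxy]benzaldehyde F1. Semi-hydrogenation (H2, Pd/CaCO3 poisoned with Pb(OAc)2, quinoline, EtOAc, rt) should give 2-bromo-4-(methoxymethoxy)-6-[(2-methylbut-3-en-2-yl)oxy]benzaldehyde F2. Wittig methylenation (Ph3PCH3Br, KOt-Bu, THF, 0 °C) should give 1-bromo-2-ethenyl-5-(methoxymethoxy)-3-[(2-methylbut-3-en-2-yl)oxy]benzene F3. Ring-closing metathesis (second-generation Grubbs catalyst RuCl2(=CHPh)(H2IMes)(PCy3), CH2Cl2, 40 °C) should then give 8, where the fallback comes back to the route. All operations stay below 45 °C so that the aryl 1,1-dimethylallyl ether does not undergo Claisen rearrangement.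

2. Step 7. At 185 °C the freshly formed ortho-(1,1-dimethylallyl)phenol may react on, by an ene-type shift of the side chain or by addition of a flanking hydroxyl to the vinyl group. The site selectivity of the protection in step 8 also depends on this compound. The fallback sets out from 10 and bypasses steps 7 and 8. Double protection (MOMCl, i-Pr2NEt, CH2Cl2) should give 2-hydroxy-4,6-bis(methoxymethoxy)benzaldehyde F4. Bromination ortho to the free hydroxyl (NBS, CH2Cl2, 0 °C) should give 3-bromo-2-hydroxy-4,6-bis(methoxymethoxy)benzaldehyde F5. An allyl–aryl Suzuki–Miyaura coupling with 4,4,5,5-tetramethyl-2-(3-methylbut-2-en-1-yl)-1,3,2-dioxaborolane, under ligand control for the branched product (Pd(OAc)2, bulky dialkylbiarylphosphine, K3PO4, THF–H2O, 40 °C), should then give 15, where the fallback comes back to the route.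

3. Step 10. The terminal ortho-ethynylphenol may cyclize before it couples or dimerize oxidatively, and oxidative addition of zerovalent palladium into the ortho-alkyl aryl bromide may be slow. The homologation of the electron-rich, phenoxide-deactivated aldehyde in step 9 may also be sluggish. The fallback forms the C2–aryl bond by Suzuki–Miyaura coupling; it sets out from 15 and 9 and bypasses step 9. Ramirez olefination of 15 (CBr4, PPh3, Et3N, CH2Cl2, 0 °C) should give 2-(2,2-dibromoethenyl)-3,5-bis(methoxymethoxy)-6-(2-methylbut-3-en-2-yl)phenol F6. Intramolecular O-vinylation (CuI, K3PO4, THF, 80 °C) should give 2-bromo-4,6-bis(methoxymethoxy)-7-(2-methylbut-3-en-2-yl)-1-benzofuran F7. Borylation of 9 (B2pin2, PdCl2(dppf), KOAc, dioxane, 90 °C) should give 2-[7-(methoxymethoxy)-2,2-dimethyl-3,4-dihydro-2H-chromen-5-yl]-4,4,5,5-tetramethyl-1,3,2-dioxaborolane F8. Coupling of F7 with F8 (Pd(PPh3)4, K2CO3, dioxane–H2O, 80 °C) should then give 18, where the fallback comes back to the route.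

**Further compounds**

F1 | step 4 | 2-bromo-4-(methoxymethoxy)-6-[(2-methylbut-3-yn-2-yl)oxy]benzaldehyde | O=Cc1c(OC(C)(C)C#C)cc(OCOC)cc1Br
F2 | step 4 | 2-bromo-4-(methoxymethoxy)-6-[(2-methylbut-3-en-2-yl)oxy]benzaldehyde | O=Cc1c(OC(C)(C)C=C)cc(OCOC)cc1Br
F3 | step 4 | 1-bromo-2-ethenyl-5-(methoxymethoxy)-3-[(2-methylbut-3-en-2-yl)oxy]benzene | C=Cc1c(OC(C)(C)C=C)cc(OCOC)cc1Br
F4 | step 7 | 2-hydroxy-4,6-bis(methoxymethoxy)benzaldehyde | O=Cc1c(O)cc(OCOC)cc1OCOC
F5 | step 7 | 3-bromo-2-hydroxy-4,6-bis(methoxymethoxy)benzaldehyde | O=Cc1c(O)c(Br)c(OCOC)cc1OCOC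
F6 | step 10 | 2-(2,2-dibromoethenyl)-3,5-bis(methoxymethoxy)-6-(2-methylbut-3-en-2-yl)phenol | BrC(Br)=Cc1c(OCOC)cc(OCOC)c(C(C)(C)C=C)c1O
F7 | step 10 | 2-bromo-4,6-bis(methoxymethoxy)-7-(2-methylbut-3-en-2-yl)-1-benzofuran | C=CC(C)(C)c1c(OCOC)cc(OCOC)c2cc(Br)oc12
F8 | step 10 | 2-[7-(methoxymethoxy)-2,2-dimethyl-3,4-dihydro-2H-chromen-5-yl]-4,4,5,5-tetramethyl-1,3,2-dioxaborolane | COCOc1cc(B2OC(C)(C)C(C)(C)O2)c2CCC(C)(C)Oc2c1
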